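With the target numbered C1 (angelate carbinol), C2 (epoxyangelate carbinol), C3=C4(Me), C5/C10 (cis ring-fusion CH), C6H2, C7=O, C8(Me)=C9 and C11 (CMe2), ring A (seven-membered) is disconnected at C3 alone. Its other six atoms (C4, C5, C10, C11, C1, C2) together with ring B form the cis-octalone available from isoprene and 4,4-dimethylcyclohex-2-enone. The key step inserts C3 between C2 and C4: the kinetic silyl enol ether C4=C2 of this octalone is cyclopropanated and the siloxycyclopropane is fragmented with FeCl3, which gives the cis-fused cycloheptenone in one operation and leaves C5/C10 untouched. The C1/C2 esters and the C7 enone follow.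

Key step: step 3

Remark: the atom labels C1–C11 defined above are used for every intermediate; all bicyclic compounds from 3 on are 5R,10S, C1 is R from 14 on and C2 is R from 17 on.
Assumption: the (R)-oxazaborolidine is written for step 1 on the basis of the usual model for 2-cycloalkenones; the sense of induction is to be checked on 3 and the (S)-catalyst taken instead if it proves opposite.
Remark: the transient centres of 7 and 8, the C4 centre of 10 and the C7/C8 centres of 14–19 are carried as mixtures, since all of them become sp2 later.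

Step 1
Reactants: 1 isoprene; 2 4,4-dimethylcyclohex-2-en-1-one
Product: 3 (4aS,8aR)-4,4,6-trimethyl-3,4,4a,5,8,8a-hexahydronaphthalen-1(2H)-one (cis-octalone: C4=O, cis H5/H10, C7=C8(Me), C11 Me2)
Conditions: (R)-3,3-diphenyl-1-(2-methylphenyl)tetrahydro-1H,3H-pyrrolo[1,2-c][1,3,2]oxazaborole (20 mol %), AlBr3 (16 mol %), isoprene (5 equiv), CH2Cl2, −40 → −20 °C
Reagents that add atoms: none
Why: Catalytic asymmetric Diels–Alder reaction: the AlBr3-activated oxazaborolidine binds the enone carbonyl and screens one face of the C5=C10 bond, the isoprene terminus next to its methyl-bearing carbon bonds to the β-carbon C10 (para orientation, methyl on C8), and suprafacial addition to the cis-enone sets C5 and C10 together as the cis ring fusion with the absolute sense fixed by the catalyst.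

Step 2
Reactants: 3 cis-octalone
Product: 5 4,4,6-trimethyl-1-(trimethylsilyloxy)-3,4,4a,5,8,8a-hexahydronaphthalene (kinetic enol ether C4(OSiMe3)=C2), via lithium enolate 4 (not isolated)
Conditions: LiN(iPr)2, THF, −78 °C; Me3SiCl, −78 → 0 °C; pentane, filtration (no aqueous work-up)
Reagents that add atoms: chlorotrimethylsilane, C[Si](C)(C)Cl
Why: Kinetic enolate formation followed by O-silylation: the hindered amide removes a proton from the C2 methylene and not from the C5 methine, so the enol ether forms away from the ring fusion and C5 is not touched.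

Step 3
Reactants: 5 kinetic silyl enol ether; 6 diiodomethane
Product: 9 (5R,10S)-cis-6,6,9-trimethylbicyclo[5.4.0]undeca-3,9-dien-2-one (C4=O, C2=C3, C7=C8), via siloxycyclopropane 7 (not isolated), via β-chloro ketone 8 (not isolated)
Conditions: Et2Zn (1.3 equiv), CH2I2 (1.3 equiv), Et2O, 0 °C → rt, then pyridine, filtration, concentration; FeCl3 (2.5 equiv), DMF, 0 °C → rt; NaOAc, MeOH, 50 °C
Reagents that add atoms: diiodomethane (6), ICI
Why: The electrophilic zinc carbenoid adds to the electron-rich enol ether C4=C2 in a concerted [2+1] cycloaddition (Simmons–Smith reaction in the Furukawa form) and so places C3 on both carbons. FeCl3 then oxidises the siloxycyclopropane by one electron, the silyl group is lost, the C4–C2 bond shared by the two rings breaks to give the C4 ketone and a secondary radical at C2, a second FeCl3 transfers chlorine to C2, and acetate removes HCl through the C3 enolate to leave C2=C3. The closest known reaction type is the Saegusa–Ito FeCl3 ring enlargement of fused siloxycyclopropanes to cycloalk-2-enones. Ring A is thus not closed by a cyclisation: the three-membered ring is closed by the [2+1] addition and the seven-membered ring arises when the bond common to the six- and three-membered rings is cut. No stereocentre is created, because the cyclopropane and CHCl centres are transient, and C5/C10 are carried through because neither takes part. The step needs site selectivity (secured by the kinetic enol ether), chemoselectivity over the C7=C8 alkene (secured by the much higher nucleophilicity of the silyl enol ether and only a small excess of carbenoid), chlorine capture faster than addition of the C2 radical to C7=C8 (secured by a high FeCl3 concentration) and retention at C5 (secured by the weak base and moderate temperature of the elimination).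

Step 4
Reactants: 9 cis-fused dienone
Product: 10 tertiary allylic alcohol (9 with C4(OH)CH3, C2=C3 kept; both C4 epimers)
Conditions: MeLi, CeCl3, THF, −78 °C
Reagents that add atoms: methyllithium, [Li]C
Why: 1,2-Addition of an organocerium reagent to the C4 carbonyl of the enone: the low basicity of the reagent suppresses enolisation toward C5 and conjugate addition, and the configuration of the new carbinol centre is irrelevant because C4 becomes sp2 in step 5.

Step 5
Reactants: 10 tertiary allylic alcohol
Product: 11 transposed enone (C2=O, C3=C4(CH3), C7=C8)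
Conditions: pyridinium chlorochromate (C5H5NH[CrO3Cl], 2.5 equiv), Celite, CH2Cl2, rt
Reagents that add atoms: pyridinium chlorochromate, [O-][Cr](=O)(=O)Cl.c1cc[nH+]cc1
Why: Babler–Dauben oxidative 1,3-transposition: the chromate ester of the tertiary allylic alcohol undergoes a [3,3] shift to C2 and is oxidised there, which gives the C2 ketone conjugated to C3=C4(Me) and moves the oxygen function next to C1.

Step 6
Reactants: 11 transposed enone
Product: 15 (1R)-1-hydroxy enone 7,8-epoxide (C1–OH on the face of H5/H10; C2=O; C3=C4), via lithium dienolate 12 (not isolated), via silyl dienol ether 13 (not isolated), via silyloxy ketone epoxide 14 (not isolated)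
Conditions: LiN(iPr)2, THF, −78 °C; Me3SiCl; 3-chloroperbenzoic acid (2.3 equiv), hexane/CH2Cl2, −20 → 0 °C; Bu4NF, AcOH, THF, 0 °C
Reagents that add atoms: 3-chloroperbenzoic acid, OOC(=O)c1cccc(Cl)c1
Why: Rubottom oxidation of the kinetic cross-conjugated dienol ether C1=C2(OSiMe3)–C3=C4 (enolisation at C1 as with isophorone-type enones): the peracid should attack C1 on the face of H5/H10, because the pseudo-axial C11 methyl group and ring B screen the other face, while the second equivalent epoxidises the electron-rich C7=C8 bond (Prilezhaev reaction) and spares the conjugated C3=C4 bond.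

Step 7
Reactants: 15 hydroxy enone epoxide
Product: 16 chlorohydrin (C7–OH, C8(Cl)CH3, trans; C1–OH and C2=O unchanged)
Conditions: HCl (1 M in Et2O, 1.2 equiv), CH2Cl2, −78 → −40 °C
Reagents that add atoms: hydrogen chloride, Cl
Why: Acid-mediated epoxide opening with Markovnikov regiochemistry: chloride attacks the tertiary carbon C8 with inversion, so the oxygen stays on C7, the carbon that must become the ring-B carbonyl, and the α′-hydroxy enone is inert to cold HCl.

Step 8
Reactants: 16 chlorohydrin
Product: 17 (1R,2R)-triol (C1–OH and C2–OH trans, C3=C4; C7–OH, C8–Cl)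
Conditions: Me4NBH(OAc)3 (5 equiv), MeCN/AcOH 1:1, −30 → −20 °C
Reagents that add atoms: none
Why: Hydroxyl-directed (Saksena–Evans) reduction: the C1 hydroxyl exchanges onto boron and delivers hydride intramolecularly to the face of the C2 carbonyl on which it sits, which sets C2 with its new hydroxyl trans to C1–OH and gives 1,2-reduction only.

Step 9
Reactants: 17 triol
Product: 18 C1/C2 acetonide (C7–OH free, C8–Cl)
Conditions: 2,2-dimethoxypropane, pyridinium p-toluenesulfonate (cat.), CH2Cl2, rt
Reagents that add atoms: 2,2-dimethoxypropane, COC(C)(C)OC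
Why: Acid-catalysed acetonide formation (transketalisation), which is thermodynamically selective for the vicinal C1/C2 diol and leaves the isolated C7 hydroxyl free.

Step 10
Reactants: 18 acetonide alcohol
Product: 19 α-chloro ketone (C7=O, C8(Cl)CH3; acetonide)
Conditions: Dess–Martin periodinane, pyridine, CH2Cl2, 0 °C → rt
Reagents that add atoms: none
Why: Dess–Martin oxidation of the hindered secondary C7 alcohol under buffered conditions that should leave the acetonide and the tertiary chloride intact.

Step 11
Reactants: 19 α-chloro ketone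
Product: 20 enone acetonide (C7=O, C8(CH3)=C9)
Conditions: LiBr, Li2CO3, DMF, 110 °C
Reagents that add atoms: none
Why: Dehydrohalogenation of a tertiary α-chloro ketone: elimination can only run toward C9 or the methyl group, and under these equilibrating conditions the endocyclic conjugated 2-methylenone (C8=C9) is expected, as in the classical preparation of 2-methylcyclohex-2-enones, while C1, C2 and C5 are no longer next to a carbonyl group.

Step 12
Reactants: 20 enone acetonide
Product: 21 (1R,2R,5R,10S)-diol enone (C1–OH, C2–OH, C3=C4, C7=O, C8=C9)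
Conditions: AcOH/H2O/THF 3:1:1, 40 °C
Reagents that add atoms: none
Why: Mild acid hydrolysis of the acetal (the trans-fused dioxolane is strained and labile), under which the enone and the allylic C2–O bond should survive.

Step 13
Reactants: 22 angelic acid ((Z)-2-methylbut-2-enoic acid)
Product: 23 (Z)-2-methylbut-2-en-1-ol
Conditions: LiAlH4, Et2O, 0 °C → rt
Reagents that add atoms: none
Why: Hydride reduction of the carboxylic acid to the primary allylic alcohol, which for alkyl-substituted acrylic acids proceeds without conjugate reduction and keeps the Z geometry.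

Step 14
Reactants: 23 (Z)-2-methylbut-2-en-1-ol
Product: 24 [(2S,3R)-2,3-dimethyloxiran-2-yl]methanol
Conditions: Ti(OiPr)4 (10 mol %), L-(+)-diethyl tartrate (14 mol %), t-BuOOH (2 equiv), 4 Å molecular sieves, CH2Cl2, −20 °C
Reagents that add atoms: tert-butyl hydroperoxide, CC(C)(C)OO
Why: Sharpless asymmetric epoxidation: the titanium–L-(+)-tartrate complex delivers oxygen to the face of the Z-trisubstituted allylic alcohol that gives the 2S,3R epoxy alcohol (the sense established for Z-allylic alcohols such as nerol), so both stereocentres are set by the catalyst.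

Step 15
Reactants: 24 epoxy alcohol
Product: 25 (2R,3R)-2,3-dimethyloxirane-2-carboxylic acid (epoxyangelic acid)
Conditions: 2,2,6,6-tetramethylpiperidin-1-oxyl (20 mol %), PhI(OAc)2 (2.2 equiv), MeCN/H2O 1:1, 0 °C → rt
Reagents that add atoms: water, O
Why: Nitroxyl-catalysed oxidation of the primary alcohol through the aldehyde hydrate to the carboxylic acid, which leaves the epoxide untouched (the C2 descriptor changes from S to R only because the substituent priorities change).

Step 16
Reactants: 21 diol enone; 25 epoxyangelic acid
Product: 27 C2 mono-ester (C2–O-epoxyangelate; C1–OH free), via mixed anhydride 26 (not isolated)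
Conditions: 25, 2,4,6-trichlorobenzoyl chloride, Et3N, THF, 0 °C; then 21, 4-(dimethylamino)pyridine, toluene, 0 °C → rt
Reagents that add atoms: none
Why: Yamaguchi esterification: the mixed anhydride, activated by 4-(dimethylamino)pyridine, should acylate the allylic C2 hydroxyl in preference to the C1 hydroxyl, which is flanked by the quaternary C11.

Step 17
Reactants: 27 C2 mono-ester; 22 angelic acid
Product: 29 CNP0332927.1 (target), via mixed anhydride 28 (not isolated)
Conditions: 22, 2,4,6-trichlorobenzoyl chloride, Et3N, toluene, rt; then 27, toluene, 80 °C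
Reagents that add atoms: none
Why: Yamaguchi-type mixed-anhydride esterification without nucleophilic catalyst, a protocol that transfers the angeloyl group to hindered alcohols without Z to E isomerisation to the tiglate.

Compound list
1 | isoprene | C=CC(C)=C | starting material
2 | 4,4-dimethylcyclohex-2-en-1-one | CC1(C)CCC(=O)C=C1 | starting material
3 | (4aS,8aR)-4,4,6-trimethyl-3,4,4a,5,8,8a-hexahydronaphthalen-1(2H)-one (cis-octalone) | C1CC(=O)[C@@H]2CC=C(C)C[C@@H]2C1(C)C | intermediate
4 | lithium enolate of 3 (C4(OLi)=C2) | C1C=C(O[Li])[C@@H]2CC=C(C)C[C@@H]2C1(C)C | intermediate (not isolated)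
5 | 4,4,6-trimethyl-1-(trimethylsilyloxy)-3,4,4a,5,8,8a-hexahydronaphthalene (kinetic enol ether, C4=C2) | C1C=C(O[Si](C)(C)C)[C@@H]2CC=C(C)C[C@@H]2C1(C)C | intermediate
6 | diiodomethane | ICI | starting material
7 | siloxycyclopropane (C3 bridging C2 and C4 of 5; both cyclopropane faces) | C1C2CC2(O[Si](C)(C)C)[C@@H]3CC=C(C)C[C@@H]3C1(C)C | intermediate (not isolated)
8 | β-chloro ketone (C4=O, C2–Cl cycloheptanone; C2 epimers) | C1C(Cl)CC(=O)[C@@H]2CC=C(C)C[C@@H]2C1(C)C | intermediate (not isolated)
9 | (5R,10S)-cis-6,6,9-trimethylbicyclo[5.4.0]undeca-3,9-dien-2-one (C4=O, C2=C3, C7=C8) | C1C=CC(=O)[C@@H]2CC=C(C)C[C@@H]2C1(C)C | intermediate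
10 | tertiary allylic alcohol (C4(OH)CH3, C2=C3, C7=C8; C4 epimers) | C1C=CC(C)(O)[C@@H]2CC=C(C)C[C@@H]2C1(C)C | intermediate
11 | enone (C2=O, C3=C4(CH3), C7=C8) | C1C(=O)C=C(C)[C@@H]2CC=C(C)C[C@@H]2C1(C)C | intermediate
12 | lithium dienolate of 11 (C1=C2(OLi)–C3=C4) | C1=C(O[Li])C=C(C)[C@@H]2CC=C(C)C[C@@H]2C1(C)C | intermediate (not isolated)
13 | trimethylsilyl dienol ether of 11 (C1=C2(OSiMe3)–C3=C4) | C1=C(O[Si](C)(C)C)C=C(C)[C@@H]2CC=C(C)C[C@@H]2C1(C)C | intermediate (not isolated)
14 | (1R)-1-(trimethylsilyloxy) enone 7,8-epoxide (C1–O cis to H5/H10) | C[Si](C)(C)O[C@H]1C(=O)C=C(C)[C@@H]2CC3OC3(C)C[C@@H]2C1(C)C | intermediate (not isolated)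
15 | (1R)-1-hydroxy enone 7,8-epoxide (C2=O, C3=C4) | O[C@H]1C(=O)C=C(C)[C@@H]2CC3OC3(C)C[C@@H]2C1(C)C | intermediate
16 | chlorohydrin (C1–OH, C2=O, C7–OH, C8(Cl)CH3 trans) | O[C@H]1C(=O)C=C(C)[C@@H]2CC(O)C(C)(Cl)C[C@@H]2C1(C)C | intermediate
17 | (1R,2R)-triol (trans C1/C2 diol, C3=C4, C7–OH, C8–Cl) | O[C@H]1[C@H](O)C=C(C)[C@@H]2CC(O)C(C)(Cl)C[C@@H]2C1(C)C | intermediate
18 | C1/C2 acetonide of 17 (C7–OH free) | CC1(C)O[C@H]2[C@H](O1)C=C(C)[C@@H]3CC(O)C(C)(Cl)C[C@@H]3C2(C)C | intermediate
19 | α-chloro ketone acetonide (C7=O, C8(Cl)CH3) | CC1(C)O[C@H]2[C@H](O1)C=C(C)[C@@H]3CC(=O)C(C)(Cl)C[C@@H]3C2(C)C | intermediate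
20 | enone acetonide (C7=O, C8(CH3)=C9) | CC1(C)O[C@H]2[C@H](O1)C=C(C)[C@@H]3CC(=O)C(C)=C[C@@H]3C2(C)C | intermediate
21 | (1R,2R,5R,10S)-diol enone (C1–OH cis and C2–OH trans to H5/H10) | O[C@H]1[C@H](O)C=C(C)[C@@H]2CC(=O)C(C)=C[C@@H]2C1(C)C | intermediate
22 | angelic acid, (Z)-2-methylbut-2-enoic acid | C/C=C(/C)C(=O)O | starting material
23 | (Z)-2-methylbut-2-en-1-ol | C/C=C(/C)CO | intermediate
24 | [(2S,3R)-2,3-dimethyloxiran-2-yl]methanol | OC[C@]1(C)O[C@@H]1C | intermediate
25 | (2R,3R)-2,3-dimethyloxirane-2-carboxylic acid | OC(=O)[C@]1(C)O[C@@H]1C | intermediate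
26 | (2R,3R)-2,3-dimethyloxirane-2-carboxylic 2,4,6-trichlorobenzoic anhydride | O=C(OC(=O)c1c(Cl)cc(Cl)cc1Cl)[C@]1(C)O[C@@H]1C | intermediate (not isolated)
27 | C2 epoxyangelate of 21 (C1–OH free) | O[C@H]1[C@H](OC(=O)[C@]2(C)O[C@@H]2C)C=C(C)[C@@H]2CC(=O)C(C)=C[C@@H]2C1(C)C | intermediate
28 | angelic 2,4,6-trichlorobenzoic anhydride | C/C=C(/C)C(=O)OC(=O)c1c(Cl)cc(Cl)cc1Cl | intermediate (not isolated)
29 | CNP0332927.1: C1 angelate, C2 (2R,3R)-epoxyangelate of 21 | C/C=C(/C)C(=O)O[C@H]1[C@H](OC(=O)[C@]2(C)O[C@@H]2C)C=C(C)[C@@H]2CC(=O)C(C)=C[C@@H]2C1(C)C | target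

Total step count: 17.
Longest linear sequence: 14 steps (steps 1–12, 16 and 17); steps 13–15 make the side-chain acid 25.

Steps most likely to fail

Step 1. The cycloaddition may be slow at the β-carbon next to the quaternary centre, and the level or sense of enantioselection may be inadequate.

Step 6. Facial selectivity of the peracid attack at C1 may be poor, so that the C1 epimer is carried along. The fallback sets out from 11 and comes back at 15. Lithium dienolate 12, made as in step 6, is oxidised with the enantiomer of (camphorylsulfonyl)oxaziridine matched to attack on the H5/H10 face, so that reagent control replaces substrate control, to give the (1R)-1-hydroxy enone with the ring-B alkene intact F1. Epoxidation of C7=C8 with 3-chloroperbenzoic acid (1.1 equiv, CH2Cl2, 0 °C) then gives 15.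

Step 3. The carbenoid may also cyclopropanate the ring-B alkene, the C2 radical may add to C7=C8 before chlorine transfer, or C5 may epimerise during the elimination. The fallback sets out from 3 and comes back at 9. Octalone 3 is homologated directly with trimethylsilyldiazomethane and Me3Al (CH2Cl2, −78 °C), the less substituted C2 methylene migrating, to the α-trimethylsilyl cycloheptanone F2. Protodesilylation (dilute HCl, THF) gives the saturated cis-fused cycloheptanone F3. Aerobic dehydrogenation with Pd(O2CCF3)2 (divalent palladium, 5 mol %), DMSO, O2 and AcOH at 80 °C, which takes place on the less substituted side, then gives dienone 9.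

Further compounds
F1 | step 6 | (1R)-1-hydroxy enone with C7=C8 intact (C2=O, C3=C4) | O[C@H]1C(=O)C=C(C)[C@@H]2CC=C(C)C[C@@H]2C1(C)C
F2 | step 3 | α-trimethylsilyl cycloheptanone (C4=O, C3–SiMe3, C7=C8) | C1CC([Si](C)(C)C)C(=O)[C@@H]2CC=C(C)C[C@@H]2C1(C)C
F3 | step 3 | saturated cis-fused cycloheptanone (C4=O, C7=C8) | C1CCC(=O)[C@@H]2CC=C(C)C[C@@H]2C1(C)C
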